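An easy step first: in the beta run at 20.0 min, Q and Uj together stand at 98.0 % of the charge, so the share of Uj can serve as the conversion of Q.

| flask | Q | J | D | G | temperature | remark | time |
|---|---|---|---|---|---|---|---|
| alpha | 10 mM (in portions, 2) | 80 mM | 200 mM | 1.6 mM | 10 °C | run made earlier; portions every 5.0 min |  |
| beta | 27 mM (in portions, 2) | 80 mM | 200 mM | 1.6 mM | 25 °C | run made earlier; portions every 5.0 min |  |
| gamma | 40 mM (in portions, 2) | 80 mM | 200 mM | 1.2 mM | 10 °C | run made earlier; portions every 5.0 min |  |
| west | 12 mM (in portions, 2) | 80.0 mM | 200 mM | 0.80 mM | 25 °C | the portions of Q follow each other after 5.0 min, the first at the start | 25 min |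
| east | 40 mM (in portions, 2) | 80.0 mM | 200 mM | 1.6 mM | 25 °C | the portions of Q follow each other after 5.0 min, the first at the start | 25 min |
| north-west | 40 mM (in portions, 2) | 80.0 mM | 200 mM | 1.6 mM | 25 °C | the portions of Q follow each other after 8.0 min, the first at the start | 25 min |
| south | 40 mM (in portions, 2) | 250 mM | 400 mM | 1.6 mM | 25 °C | the portions of Q follow each other after 5.0 min, the first at the start | 25 min |
| south-west | 40 mM (in portions, 2) | 80.0 mM | 200 mM | 0.50 mM | 25 °C | the portions of Q follow each other after 1.5 min, the first at the start | 25 min |

| run | time / min | Uj / % | Q / % |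
|---|---|---|---|
| alpha | 2.00 | 0 | 49 |
| alpha | 5.00 | 6 | 45 |
| alpha | 10.0 | 9 | 90 |
| alpha | 15.0 | 16 | 84 |
| alpha | 20.0 | 20 | 78 |
| alpha | 30.0 | 27 | 72 |
| alpha | 40.0 | 34 | 65 |
| beta | 1.00 | 2 | 48 |
| beta | 2.50 | 5 | 45 |
| beta | 5.00 | 8 | 42 |
| beta | 8.00 | 15 | 87 |
| beta | 10.0 | 16 | 83 |
| beta | 15.0 | 21 | 80 |
| beta | 20.0 | 24 | 74 |
| gamma | 8.00 | 6 | 93 |
| gamma | 15.0 | 13 | 90 |
| gamma | 20.0 | 16 | 83 |
| gamma | 30.0 | 22 | 79 |
| gamma | 40.0 | 24 | 73 |

(each reading ± 1.5 percentage points)

- ranking by amount of Uj, in percent of the Q charged, from high to low, at 25 min (west / east / north-west / south / south-west)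
- the amount of Uj, in percent of the Q charged of the flask you put first, at 25 min
- the amount of Uj, in percent of the Q charged of the flask you put last, at 25 min

- the numbers in the tables scatter with a standard deviation of 1.5 percentage points

The two of us part over south, the flask with more J and more D, because the earlier runs all held J at 80 mM and D at 200 mM. The forecast puts south first at 38 %, with a range of 25 % to 60 %, and low at 12 %, in the order south > east > north-west > west > south-west. Of south it says: “South is a guess: more reagent probably speeds the reaction”.

My own reckoning replaces the bending curve by its mean. Divide the natural logarithm of the inverse of the unconverted share by the time. For the beta run, with the Uj reading at 20.0 min, that gives 0.0137 /min. This is the mean pace, a pseudo-first-order constant averaged over the run, and it is a reading that carries the scatter. It transfers to east because beta shares J, D, G, the temperature and the portion interval with east, and differs in Q, 27 mM against 40 mM.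

Carried to 25 min, the mean pace gives east 29.0 %. The error of the mean can be checked. The beta run gained 3 points in its last 5.00 min, and adding that gain once more gives 27.0 %. So the mean runs high by about a reading's scatter.

My view is that each turn takes one J, so the pace goes with the J charged, and that D stands by. South has 3.12 times the J of east, so my figure for south is 65.8 %. The forecast's 38 % asks for a pace just 1.40 times the mean pace, so J would be a weak lever. Here the two of us differ.

    Q + J + G → G + Uj (k = 297 /M²/min, Ea = 36.0 kJ/mol)
    D + J + G → G + Qi (k = 163 /M²/min, Ea = 46.0 kJ/mol)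
    J → Z (k = 8.76 × 10⁻⁵ /min, Ea = 114 kJ/mol)
    2 G → X (k = 12.9 /M/min, Ea = 64.0 kJ/mol)
    G → E (k = 0.00186 /min, Ea = 97.0 kJ/mol)
    (constants at 25 °C)

The flasks rank south > east > north-west > west > south-west. South gives 53.6 %, which is 16 points above the forecast and 12 points below my figure, so mine stands nearer; south-west gives 17.7 %. At the end of south, Qi stands at 169 mM against 21.4 mM of Uj, and each of the two takes one J. The mean pace, scaled by J, gives 65.8 % for a neighbour of south with D at 160 mM, and that flask gives 69.1 %. Another neighbour of south, with J at 100 mM and D still at 400 mM, is held against the scaled pace's 34.9 %: that flask gives 24.5 %, with J down to 16.8 % of its charge.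

All runs are calculated for an exercise; scatter was added.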